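**Strategy.** The decalin is built in one step from an open-chain tetraene (labdane numbering: C4 carries the gem-dimethyl group, C5 and C10 are the ring-fusion carbons). Hydrogen-atom transfer to a terminal isopropenyl group gives the C4 radical, which closes ring A at C5. The C10 radical then closes ring B at C9, and loss of a sulfonyl radical from C7 fixes the C7=C8 olefin. The step exploits the head-to-tail isoprenoid pattern C4(CH3)2–C5(H)–C10(CH3) of the trans-fused rings A and B. The C2 silyloxy stereocentre, from (S)-epichlorohydrin, sits equatorial and sets C5 and C10. Ring B is oxidised afterwards at C6 and C7.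

Key step: step 11

Remark on the chemistry: labdane numbering is used throughout (C11–C15 side chain, C15 the primary alcohol carbon); compound 16 is used as the mixture of epimers at its sulfonyl carbon (C7), which step 11 makes trigonal.

**Step 1**
Reactants: 1 (S)-epichlorohydrin
Product: 2 (2S)-1-chloro-4-methylpent-4-en-2-ol
Conditions: isopropenylmagnesium bromide, CuI (copper monoiodide, cat.), THF, −40 → 0 °C
Reagents that add atoms: isopropenylmagnesium bromide, C=C(C)[Mg]Br
Why: Copper-catalysed Grignard opening of the epoxide occurs at its unsubstituted carbon, so the C–O stereocentre of 1 (the later C2) is not touched and the chloride is kept for the next epoxide.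

**Step 2**
Reactants: 2 (2S)-1-chloro-4-methylpent-4-en-2-ol
Product: 4 (4S)-6-methylhept-6-en-1-yn-4-ol, via epoxide 3 (not isolated)
Conditions: lithium acetylide–ethylenediamine complex (excess), DMSO, 0 °C → rt
Reagents that add atoms: lithium acetylide, [Li]C#C
Why: Excess acetylide first closes the chlorohydrin to epoxide 3 (intramolecular Williamson reaction) and then opens it at the CH2 terminus (acetylide epoxide opening), again without touching the carbinol centre.

**Step 3**
Reactants: 4 (4S)-6-methylhept-6-en-1-yn-4-ol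
Product: 5 (4S)-4-(tert-butyldimethylsilyloxy)-6-methylhept-6-en-1-yne
Conditions: TBSCl, imidazole, DMF, rt
Reagents that add atoms: tert-butylchlorodimethylsilane, CC(C)(C)[Si](C)(C)Cl
Why: Routine silylation of the secondary alcohol (silyl ether formation), which also provides the bulky group that must sit equatorial in step 11.

**Step 4**
Reactants: 5 (4S)-4-(tert-butyldimethylsilyloxy)-6-methylhept-6-en-1-yne
Product: 8 (2E,5S)-5-(tert-butyldimethylsilyloxy)-3,7-dimethylocta-2,7-dien-1-ol, via alkenylalane 6 (not isolated), via lithium alanate 7 (not isolated)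
Conditions: Me3Al, Cp2ZrCl2 (cat.), CH2Cl2, rt; then n-BuLi, THF/hexane, −78 → 0 °C; then (CH2O)n, rt
Reagents that add atoms: trimethylaluminium, C[Al](C)C; formaldehyde (as paraformaldehyde), C=O
Why: Zirconium-catalysed syn-carboalumination of the terminal alkyne (Negishi carboalumination) puts CH3 on the internal and aluminium on the terminal carbon while the isopropenyl group stays inert, and hydroxymethylation of the alanate with formaldehyde occurs with retention, which fixes the E-trisubstituted C5=C10 olefin.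

**Step 5**
Reactants: 8 (2E,5S)-5-(tert-butyldimethylsilyloxy)-3,7-dimethylocta-2,7-dien-1-ol
Product: 9 (4S,6E)-8-bromo-4-(tert-butyldimethylsilyloxy)-2,6-dimethylocta-1,6-diene
Conditions: CBr4, PPh3, 2,6-lutidine, CH2Cl2, 0 °C
Reagents that add atoms: tetrabromomethane, BrC(Br)(Br)Br
Why: The Appel reaction converts the primary allylic alcohol into the bromide under buffered conditions without allylic shift.

**Step 6**
Reactants: 10 geraniol
Product: 11 geranyl tert-butyldiphenylsilyl ether
Conditions: TBDPSCl, imidazole, CH2Cl2, rt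
Reagents that add atoms: tert-butylchlorodiphenylsilane, CC(C)(C)[Si](Cl)(c1ccccc1)c1ccccc1
Why: Routine silylation of the primary alcohol (silyl ether formation) with a group that outlasts the later cleavage of the TBS ether.

**Step 7**
Reactants: 11 geranyl tert-butyldiphenylsilyl ether
Product: 12 (2E,6E)-8-(tert-butyldiphenylsilyloxy)-2,6-dimethylocta-2,6-dien-1-ol
Conditions: SeO2 (cat.), t-BuOOH, CH2Cl2, 0 °C → rt
Reagents that add atoms: tert-butyl hydroperoxide, CC(C)(C)OO
Why: SeO2-catalysed allylic oxidation (ene reaction then 2,3-sigmatropic shift) hydroxylates the E-methyl group of the terminal olefin, the other olefin being deactivated by its allylic oxygen.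

**Step 8**
Reactants: 12 (2E,6E)-8-(tert-butyldiphenylsilyloxy)-2,6-dimethylocta-2,6-dien-1-ol
Product: 13 [(2E,6E)-8-bromo-3,7-dimethylocta-2,6-dienyloxy](tert-butyl)diphenylsilane
Conditions: CBr4, PPh3, CH2Cl2, 0 °C
Reagents that add atoms: tetrabromomethane, BrC(Br)(Br)Br
Why: The Appel reaction gives the primary allylic bromide with the olefin geometry unchanged.

**Step 9**
Reactants: 13 [(2E,6E)-8-bromo-3,7-dimethylocta-2,6-dienyloxy](tert-butyl)diphenylsilane
Product: 14 [(2E,6E)-8-(tert-butyldiphenylsilyloxy)-2,6-dimethylocta-2,6-dienyl] phenyl sulfone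
Conditions: PhSO2Na, DMF, rt
Reagents that add atoms: sodium benzenesulfinate, [Na+].[O-]S(=O)c1ccccc1
Why: SN2 displacement of the primary allylic bromide by sulfinate at sulfur gives the allylic sulfone, whose CH2 is the later C7.

**Step 10**
Reactants: 14 [(2E,6E)-8-(tert-butyldiphenylsilyloxy)-2,6-dimethylocta-2,6-dienyl] phenyl sulfone; 9 (4S,6E)-8-bromo-4-(tert-butyldimethylsilyloxy)-2,6-dimethylocta-1,6-diene
Product: 16 (4S,6E,10E,14E)-4-(tert-butyldimethylsilyloxy)-16-(tert-butyldiphenylsilyloxy)-2,6,10,14-tetramethyl-9-(phenylsulfonyl)hexadeca-1,6,10,14-tetraene, via lithiated sulfone 15 (not isolated)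
Conditions: n-BuLi, THF, −78 °C; then 9, −78 → −20 °C
Reagents that add atoms: none
Why: The allyl-stabilised α-sulfonyl carbanion is alkylated at its α-carbon by the primary allylic bromide (SN2 sulfone alkylation), which joins C6 to C7; the new centre at C7 is not controlled because step 11 removes it.

**Step 11**
Reactants: 16 (4S,6E,10E,14E)-4-(tert-butyldimethylsilyloxy)-16-(tert-butyldiphenylsilyloxy)-2,6,10,14-tetramethyl-9-(phenylsulfonyl)hexadeca-1,6,10,14-tetraene
Product: 17 2α-(tert-butyldimethylsilyloxy)-15-(tert-butyldiphenylsilyloxy)labda-7,13E-diene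
Conditions: Fe(acac)3 (0.3 equiv), PhSiH3, Na2HPO4, EtOH/ethylene glycol, 60 °C, argon
Reagents that add atoms: none
Why: Proposed new method: The iron hydride formed from Fe(acac)3 and PhSiH3 should transfer a hydrogen atom to the terminal CH2 of the isopropenyl group, and the tertiary C4 radical adds 6-endo-trig to C5 of the E-C5=C10 olefin (ring A, bond C4–C5); the tertiary C10 radical then adds 6-endo-trig to C9 of the E-C8=C9 allyl sulfone (ring B, bond C9–C10), and the C8 radical expels PhSO2• by β-scission, which places the olefin at C7=C8 while divalent iron reduces the sulfonyl radical to sulfinate and returns trivalent iron. The closest known reaction types are iron-mediated hydrogen-atom-transfer radical bicyclizations of isopropenyl polyenes that end at an electron-poor olefin, Cp2TiCl-mediated radical epoxypolyene bicyclizations, and radical allylation by addition–fragmentation of allyl sulfones; only their combination is new. Both rings close through chair-like transition states with net anti addition across the E-C5=C10 bond, so C5–H and the C10 methyl group end trans (trans-decalin) and the C9 chain equatorial. The absolute sense is set by the C2 silyloxy group, which stays equatorial in the ring A chair because an axial position would meet the axial C10 methyl and one C4 methyl group, so the (S)-centre should give 5α-H and 10β-CH3; C9 follows from the E-C8=C9 geometry and is removed later. The step needs initiation at the 1,1-disubstituted olefin rather than at the three more hindered trisubstituted ones, 6-endo rather than 5-exo closure (attack at the less substituted olefin carbon gives tertiary radicals each time) and cyclization faster than reduction of the radicals (low stationary hydride concentration). Both epimers of 16 converge because C7 becomes trigonal.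

**Step 12**
Reactants: 17 2α-(tert-butyldimethylsilyloxy)-15-(tert-butyldiphenylsilyloxy)labda-7,13E-diene
Product: 18 2α-(tert-butyldimethylsilyloxy)-15-(tert-butyldiphenylsilyloxy)labda-7,13E-dien-6-one
Conditions: CrO3, 3,5-dimethylpyrazole, CH2Cl2, −20 °C
Reagents that add atoms: chromium trioxide, O=[Cr](=O)=O
Why: Allylic oxidation with CrO3–3,5-dimethylpyrazole converts the ring methylene next to the CH end of the trisubstituted C7=C8 olefin (C6) into the enone, while the C13 olefin, deactivated by its allylic silyloxy group, should react more slowly.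

**Step 13**
Reactants: 18 2α-(tert-butyldimethylsilyloxy)-15-(tert-butyldiphenylsilyloxy)labda-7,13E-dien-6-one
Product: 21 2α-(tert-butyldimethylsilyloxy)-15-(tert-butyldiphenylsilyloxy)-7α-hydroxylabda-8,13E-dien-6-one, via silyl dienol ether 19 (not isolated), via lithium dienolate 20 (not isolated)
Conditions: TMSOTf, Et3N, CH2Cl2, 0 °C → rt; then MeLi, THF, 0 °C; then 2-(phenylsulfonyl)-3-phenyloxaziridine, −78 °C; AcOH quench at −78 °C
Reagents that add atoms: 2-(phenylsulfonyl)-3-phenyloxaziridine, O=S(=O)(N1OC1c1ccccc1)c1ccccc1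
Why: Soft enolisation under equilibrating conditions should give the endocyclic, more substituted 6-silyloxy-6,8-diene (loss of 9α-H rather than a C8-methyl proton or the hindered C5–H), MeLi releases the lithium dienolate, and the oxaziridine attacks its α-carbon C7 from the α-face opposite the axial C10 methyl group (deconjugative α-hydroxylation of an extended enolate), which installs the 7α-hydroxyl and the C8=C9 olefin together.

**Step 14**
Reactants: 21 2α-(tert-butyldimethylsilyloxy)-15-(tert-butyldiphenylsilyloxy)-7α-hydroxylabda-8,13E-dien-6-one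
Product: 22 2α-(tert-butyldimethylsilyloxy)-15-(tert-butyldiphenylsilyloxy)labda-8,13E-diene-6β,7α-diol
Conditions: NaBH4, CeCl3·7H2O, MeOH, −40 → 0 °C
Reagents that add atoms: none
Why: In this Luche reduction hydride should add to C6 from the α-face, because the β-face is closed by the syn-axial C4 and C10 methyl groups and the 7α-hydroxyl can guide the borohydride to its own side, which gives the 6β-alcohol and thus the trans-diaxial 6β,7α-diol.

**Step 15**
Reactants: 22 2α-(tert-butyldimethylsilyloxy)-15-(tert-butyldiphenylsilyloxy)labda-8,13E-diene-6β,7α-diol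
Product: 23 15-(tert-butyldiphenylsilyloxy)labda-8,13E-diene-2α,6β,7α-triol
Conditions: HF·pyridine, pyridine, THF, 0 °C
Reagents that add atoms: none
Why: Under buffered HF the secondary TBS ether should be cleaved faster than the primary TBDPS ether (selective desilylation), and the weakly acidic medium spares the allylic 7α-alcohol.

**Step 16**
Reactants: 23 15-(tert-butyldiphenylsilyloxy)labda-8,13E-diene-2α,6β,7α-triol
Product: 24 2α,6β,7α-triacetoxy-15-(tert-butyldiphenylsilyloxy)labda-8,13E-diene
Conditions: Ac2O, DMAP, pyridine, 50 °C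
Reagents that add atoms: acetic anhydride, CC(=O)OC(C)=O
Why: DMAP-catalysed acylation (esterification) acetylates all three secondary alcohols, the hindered axial 6β-hydroxyl needing the excess reagent and warming, with no change at any stereocentre.

**Step 17**
Reactants: 24 2α,6β,7α-triacetoxy-15-(tert-butyldiphenylsilyloxy)labda-8,13E-diene
Product: 25 2α,6β,7α-triacetoxylabda-8,13E-dien-15-ol (CNP0305346.2)
Conditions: HF·pyridine, THF, rt
Reagents that add atoms: none
Why: Fluoride-mediated desilylation under acidic, non-basic conditions frees the primary allylic alcohol without hydrolysis or migration of the three acetates.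

**Compound list**

1 | (S)-epichlorohydrin | ClC[C@@H]1CO1 | starting material
2 | (2S)-1-chloro-4-methylpent-4-en-2-ol | C=C(C)C[C@H](O)CCl | intermediate
3 | (2S)-2-(2-methylprop-2-enyl)oxirane | C=C(C)C[C@H]1CO1 | intermediate (not isolated)
4 | (4S)-6-methylhept-6-en-1-yn-4-ol | C=C(C)C[C@H](O)CC#C | intermediate
5 | (4S)-4-(tert-butyldimethylsilyloxy)-6-methylhept-6-en-1-yne | C=C(C)C[C@H](O[Si](C)(C)C(C)(C)C)CC#C | intermediate
6 | [(1E,4S)-4-(tert-butyldimethylsilyloxy)-2,6-dimethylhepta-1,6-dienyl]dimethylalane | C=C(C)C[C@H](O[Si](C)(C)C(C)(C)C)C/C(C)=C/[Al](C)C | intermediate (not isolated)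
7 | lithium butyl[(1E,4S)-4-(tert-butyldimethylsilyloxy)-2,6-dimethylhepta-1,6-dienyl]dimethylaluminate | [Li+].C=C(C)C[C@H](O[Si](C)(C)C(C)(C)C)C/C(C)=C/[Al-](C)(C)CCCC | intermediate (not isolated)
8 | (2E,5S)-5-(tert-butyldimethylsilyloxy)-3,7-dimethylocta-2,7-dien-1-ol | C=C(C)C[C@H](O[Si](C)(C)C(C)(C)C)C/C(C)=C/CO | intermediate
9 | (4S,6E)-8-bromo-4-(tert-butyldimethylsilyloxy)-2,6-dimethylocta-1,6-diene | C=C(C)C[C@H](O[Si](C)(C)C(C)(C)C)C/C(C)=C/CBr | intermediate
10 | geraniol | CC(C)=CCC/C(C)=C/CO | starting material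
11 | geranyl tert-butyldiphenylsilyl ether | CC(C)=CCC/C(C)=C/CO[Si](c1ccccc1)(c1ccccc1)C(C)(C)C | intermediate
12 | (2E,6E)-8-(tert-butyldiphenylsilyloxy)-2,6-dimethylocta-2,6-dien-1-ol | OC/C(C)=C/CC/C(C)=C/CO[Si](c1ccccc1)(c1ccccc1)C(C)(C)C | intermediate
13 | [(2E,6E)-8-bromo-3,7-dimethylocta-2,6-dienyloxy](tert-butyl)diphenylsilane | BrC/C(C)=C/CC/C(C)=C/CO[Si](c1ccccc1)(c1ccccc1)C(C)(C)C | intermediate
14 | [(2E,6E)-8-(tert-butyldiphenylsilyloxy)-2,6-dimethylocta-2,6-dienyl] phenyl sulfone | O=S(=O)(C/C(C)=C/CC/C(C)=C/CO[Si](c1ccccc1)(c1ccccc1)C(C)(C)C)c1ccccc1 | intermediate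
15 | α-lithio derivative of sulfone 14 | [Li+].O=S(=O)([CH-]/C(C)=C/CC/C(C)=C/CO[Si](c1ccccc1)(c1ccccc1)C(C)(C)C)c1ccccc1 | intermediate (not isolated)
16 | (4S,6E,10E,14E)-4-(tert-butyldimethylsilyloxy)-16-(tert-butyldiphenylsilyloxy)-2,6,10,14-tetramethyl-9-(phenylsulfonyl)hexadeca-1,6,10,14-tetraene (both epimers at C9 of the chain) | C=C(C)C[C@H](O[Si](C)(C)C(C)(C)C)C/C(C)=C/CC(S(=O)(=O)c1ccccc1)/C(C)=C/CC/C(C)=C/CO[Si](c1ccccc1)(c1ccccc1)C(C)(C)C | intermediate
17 | 2α-(tert-butyldimethylsilyloxy)-15-(tert-butyldiphenylsilyloxy)labda-7,13E-diene | CC(C)(C)[Si](C)(C)O[C@H]1CC(C)(C)[C@@H]2CC=C(C)[C@H](CC/C(C)=C/CO[Si](c3ccccc3)(c3ccccc3)C(C)(C)C)[C@@]2(C)C1 | intermediate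
18 | 2α-(tert-butyldimethylsilyloxy)-15-(tert-butyldiphenylsilyloxy)labda-7,13E-dien-6-one | CC(C)(C)[Si](C)(C)O[C@H]1CC(C)(C)[C@@H]2C(=O)C=C(C)[C@H](CC/C(C)=C/CO[Si](c3ccccc3)(c3ccccc3)C(C)(C)C)[C@@]2(C)C1 | intermediate
19 | 2α-(tert-butyldimethylsilyloxy)-15-(tert-butyldiphenylsilyloxy)-6-(trimethylsilyloxy)labda-6,8,13E-triene | CC(C)(C)[Si](C)(C)O[C@H]1CC(C)(C)[C@@H]2C(O[Si](C)(C)C)=CC(C)=C(CC/C(C)=C/CO[Si](c3ccccc3)(c3ccccc3)C(C)(C)C)[C@@]2(C)C1 | intermediate (not isolated)
20 | lithium 2α-(tert-butyldimethylsilyloxy)-15-(tert-butyldiphenylsilyloxy)labda-6,8,13E-trien-6-olate | [Li+].CC(C)(C)[Si](C)(C)O[C@H]1CC(C)(C)[C@@H]2C([O-])=CC(C)=C(CC/C(C)=C/CO[Si](c3ccccc3)(c3ccccc3)C(C)(C)C)[C@@]2(C)C1 | intermediate (not isolated)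
21 | 2α-(tert-butyldimethylsilyloxy)-15-(tert-butyldiphenylsilyloxy)-7α-hydroxylabda-8,13E-dien-6-one | CC(C)(C)[Si](C)(C)O[C@H]1CC(C)(C)[C@@H]2C(=O)[C@@H](O)C(C)=C(CC/C(C)=C/CO[Si](c3ccccc3)(c3ccccc3)C(C)(C)C)[C@@]2(C)C1 | intermediate
22 | 2α-(tert-butyldimethylsilyloxy)-15-(tert-butyldiphenylsilyloxy)labda-8,13E-diene-6β,7α-diol | CC(C)(C)[Si](C)(C)O[C@H]1CC(C)(C)[C@@H]2[C@H](O)[C@@H](O)C(C)=C(CC/C(C)=C/CO[Si](c3ccccc3)(c3ccccc3)C(C)(C)C)[C@@]2(C)C1 | intermediate
23 | 15-(tert-butyldiphenylsilyloxy)labda-8,13E-diene-2α,6β,7α-triol | O[C@H]1CC(C)(C)[C@@H]2[C@H](O)[C@@H](O)C(C)=C(CC/C(C)=C/CO[Si](c3ccccc3)(c3ccccc3)C(C)(C)C)[C@@]2(C)C1 | intermediate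
24 | 2α,6β,7α-triacetoxy-15-(tert-butyldiphenylsilyloxy)labda-8,13E-diene | CC(=O)O[C@H]1CC(C)(C)[C@@H]2[C@H](OC(C)=O)[C@@H](OC(C)=O)C(C)=C(CC/C(C)=C/CO[Si](c3ccccc3)(c3ccccc3)C(C)(C)C)[C@@]2(C)C1 | intermediate
25 | 2α,6β,7α-triacetoxylabda-8,13E-dien-15-ol (CNP0305346.2) | CC(=O)O[C@H]1CC(C)(C)[C@@H]2[C@H](OC(C)=O)[C@@H](OC(C)=O)C(C)=C(CC/C(C)=C/CO)[C@@]2(C)C1 | target

**Step count.** Total: 17 steps. Longest linear sequence: 13 steps (steps 1–5, then 10–17); the geraniol branch (steps 6–9) joins at step 10.

**Steps most likely to fail**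

1. Step 11 (Proposed new method). The first 6-endo closure onto the unactivated C5=C10 olefin may be slower than reduction of the tertiary C4 radical by the iron hydride, or hydrogen-atom transfer may start at a trisubstituted olefin. Fallback with known chemistry, setting out from 16: hydride displacement of the allylic sulfone catalysed by zerovalent palladium (PdCl2(dppp), LiBHEt3, THF, 0 °C) gives the sulfone-free all-E tetraene F1. F1 is closed by the established radical–polar crossover bicyclization of isopropenyl polyenes (Co(salen) [N,N'-bis(salicylidene)ethylenediaminocobalt, divalent cobalt], N-fluoro-2,4,6-trimethylpyridinium tetrafluoroborate, PhSiH3, hexafluoroisopropanol). There the C4 cation forms C4–C5 and C9–C10 in a cation–olefin cascade under the same control by the equatorial C2 silyloxy group. Proton loss from C8 gives 17 together with its exocyclic isomer, the labda-8(17),13E-diene F2, which is moved into the ring with catalytic iodine in benzene, as is known for 8(17)-labdenes. The route is rejoined at 17.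

2. Step 13. Enolisation may remove a proton of the C8 methyl group instead of 9α-H and so lead to the exocyclic olefin, or the oxidant may attack the γ-carbon C9. Fallback setting out from 18: Luche reduction (NaBH4, CeCl3·7H2O, MeOH) gives the 6β-allylic alcohol F3 by hydride attack from the α-face. A Schenck ene reaction with singlet oxygen (O2, tetraphenylporphyrin, light, CH2Cl2) should then place oxygen on C7 from the open α-face, with removal of the axial 9α-H and shift of the olefin to C8=C9, giving the 7α-hydroperoxide F4. Reduction with PPh3 gives diol 22, where the route is rejoined.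

3. Step 12. Oxidation may also occur at the allylic positions of the side-chain olefin (C12, C16, C15), or over-oxidation may take place. Fallback setting out from 17: electrophilic hydroxyselenation (PhSeCl, H2O, MeCN), which should prefer the more electron-rich ring olefin and add trans-diaxially, gives the 7α-phenylselanyl 8β-alcohol F5. Oxidation with H2O2 and syn-elimination of the selenoxide away from the carbinol carbon gives the tertiary allylic alcohol F6 with a C6=C7 olefin. Oxidative 1,3-transposition with pyridinium chlorochromate (Babler–Dauben oxidation) gives enone 18, where the route is rejoined.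

**Further compounds**

F1 | step 11 | (4S,6E,10E,14E)-4-(tert-butyldimethylsilyloxy)-16-(tert-butyldiphenylsilyloxy)-2,6,10,14-tetramethylhexadeca-1,6,10,14-tetraene | C=C(C)C[C@H](O[Si](C)(C)C(C)(C)C)C/C(C)=C/CC/C(C)=C/CC/C(C)=C/CO[Si](c1ccccc1)(c1ccccc1)C(C)(C)C
F2 | step 11 | 2α-(tert-butyldimethylsilyloxy)-15-(tert-butyldiphenylsilyloxy)labda-8(17),13E-diene | CC(C)(C)[Si](C)(C)O[C@H]1CC(C)(C)[C@@H]2CCC(=C)[C@H](CC/C(C)=C/CO[Si](c3ccccc3)(c3ccccc3)C(C)(C)C)[C@@]2(C)C1
F3 | step 13 | 2α-(tert-butyldimethylsilyloxy)-15-(tert-butyldiphenylsilyloxy)labda-7,13E-dien-6β-ol | CC(C)(C)[Si](C)(C)O[C@H]1CC(C)(C)[C@@H]2[C@H](O)C=C(C)[C@H](CC/C(C)=C/CO[Si](c3ccccc3)(c3ccccc3)C(C)(C)C)[C@@]2(C)C1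
F4 | step 13 | 2α-(tert-butyldimethylsilyloxy)-15-(tert-butyldiphenylsilyloxy)-7α-hydroperoxylabda-8,13E-dien-6β-ol | CC(C)(C)[Si](C)(C)O[C@H]1CC(C)(C)[C@@H]2[C@H](O)[C@@H](OO)C(C)=C(CC/C(C)=C/CO[Si](c3ccccc3)(c3ccccc3)C(C)(C)C)[C@@]2(C)C1
F5 | step 12 | 2α-(tert-butyldimethylsilyloxy)-15-(tert-butyldiphenylsilyloxy)-7α-(phenylselanyl)labd-13E-en-8β-ol | CC(C)(C)[Si](C)(C)O[C@H]1CC(C)(C)[C@@H]2C[C@@H]([Se]c3ccccc3)[C@](C)(O)[C@H](CC/C(C)=C/CO[Si](c3ccccc3)(c3ccccc3)C(C)(C)C)[C@@]2(C)C1
F6 | step 12 | 2α-(tert-butyldimethylsilyloxy)-15-(tert-butyldiphenylsilyloxy)labda-6,13E-dien-8β-ol | CC(C)(C)[Si](C)(C)O[C@H]1CC(C)(C)[C@@H]2C=C[C@](C)(O)[C@H](CC/C(C)=C/CO[Si](c3ccccc3)(c3ccccc3)C(C)(C)C)[C@@]2(C)C1
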